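## Analysis of the target

Compound 14 is a daucane sesquiterpene ester: a trans-fused bicyclo[5.3.0]decane in which a cyclopentane (C1–C2–C3–C4–C5) and a cycloheptane (C1–C5–C6–C7–C8–C9–C10) share the C1–C5 bond. Daucane numbering is used for every compound below: C1 carries the angular methyl, C4 the hydroxyl and the isopropyl group, C6 the 4-methoxybenzoate, C8 a methyl group, and C8–C9 the epoxide. There are six stereocentres, (1R,4R,5S,6S,8R,9S); C4, C5 and C1 are contiguous and two of them are fully substituted. On the cyclopentane the angular methyl, the C4 hydroxyl and the C5–C6 bond lie on one face and the isopropyl group, H5 and C10 on the other, so the ring fusion is trans. The ester oxygen on C6 and the epoxide oxygen lie on the face of H5, anti to the angular methyl, and O4/O6 are 1,3-anti. The sensitive groups are the trisubstituted epoxide (the C4 hydroxyl on the opposite face is placed for transannular opening under acid), the aryl ester, and the O4–C4–C5–C6 array, which can lose O4 by β-elimination or retro-aldol cleavage whenever C6 is a carbonyl carbon. The hard part is C5, wedged between the quaternary C1 and the tertiary carbinol C4, together with the 1,3-relation of C1 and C4, for which the substrate offers no clear steric bias. The feature that invites the chosen move is the five-membered ring: C1 (methyl) and C4 (hydroxyl, isopropyl) are linked through C5 on one side and C2–C3 on the other, and C5 bears the one-carbon branch C6. This is the skeleton, oxygen atom and stereocentre of p-menth-1-en-4-ol (compound 1) with its ring carbon C2 turned out of the ring.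

## Retrosynthetic reasoning

14 ⇒ 13. The last bond cut is the O4–benzyl bond of a 4-methoxybenzyl ether. The tertiary hydroxyl stays masked through every basic, Lewis-acidic and oxidative step, cannot open the epoxide, and is released under neutral oxidative conditions that spare epoxide and ester.

13 ⇒ 11 + 12. The ester C–O bond at C6 is cut. In 11 the C6 hydroxyl is the only free hydroxyl, so the acylation needs no selectivity.

11 ⇒ 10. The two C–O bonds of the epoxide are cut back to the C8=C9 alkene. The homoallylic C6 hydroxyl of 10 lies on the face that must receive the oxygen, so it can deliver it.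

10 ⇒ 9. The C8=C9 bond is cut by a ring-closing metathesis transform. This opens the seven-membered ring to a cyclopentane with an allyl group on C1 and a 2-methylallyl carbinol on C5; the alkene is formed exactly where the epoxide is needed.

9 ⇒ 8. The C6–C7 bond is cut to aldehyde 8. In 8 the formyl group and O4 are cis on the cyclopentane, so a chelate between them can expose one face of the carbonyl and set C6.

8 ⇒ 6 (through 7). The C1–C10 bond is cut by an anionic oxy-Cope transform. The quaternary centre C1 is thereby traced to a secondary carbinol at C6, which an asymmetric allylation can set under reagent control; direct conjugate addition to C1 would have to rely on the weak 1,3-bias from C4. C5 then follows by equilibration of the aldehyde.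

6 ⇒ 4. The C6–allyl bond is cut to enal 4.

4 ⇒ 2 (through 3). The C1=C5 bond is cut (aldol condensation transform) and the six-membered ring is re-formed by joining C1 to C6 (ozonolysis transform). This is the key disconnection: ten of the fifteen skeletal carbons, the C4 oxygen and the C4 stereocentre are traced to one terpene, and the cyclopentane is a contracted cyclohexene.

2 ⇒ 1. The ether is cut to the commercial terpene alcohol 1.

## Alternatives that were turned down

Alternative 1: The textbook route. The C8=C9 bond is closed by ring-closing metathesis on a cyclopentane taken from A1 through the known ring-contracted enal A2, which leads to the C4-deoxy bicycle A3. It was turned down because A3 lacks O4. The hydroxyl would have to be introduced late at a non-activated tertiary C–H flanked by C5, in competition with H5, the isopropyl methine and four allylic positions, or by hydration of a C3=C4 or C4=C11 alkene with no control of the C4 configuration. This costs at least four extra steps for the centre that 1 supplies for nothing.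

Alternative 2: The aldol disconnection of C4–C5, suggested by the O4–C4–C5–C6–O6 array: cycloheptenone A4 is closed to hydroxy ketone A5. It was turned down for three reasons. The C5 enolate is endocyclic in the seven-membered ring, so the tether on C1 can reach it only from its own face, and the kinetic product is cis-fused. Under reversible conditions the natural isomer and the cis-fused isomer with C4 and C5 both inverted differ only in whether the methyl or the C10 methylene on C1 is syn, so C1 cannot control C4. A4 also needs its own asymmetric synthesis of the quaternary centre and carries a β,γ-unsaturated ketone that conjugates easily.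

Alternative 3: An asymmetric (4+3) cycloaddition, forming C7–C8 and C1–C10 in one step. A chiral dirhodium catalyst would cyclopropanate siloxydiene A6 with the vinylcarbenoid from A7, and the cis-divinylcyclopropane would undergo Cope rearrangement to A8. It builds the seven-membered ring and the quaternary C1 at once, but A8 carries an ester where the C8 methyl must be (three redox steps) and has no handle at C4. A diene that already carries the C4 centre would force the Cope step onto the face of the isopropyl group, and A7 itself takes three steps. The route would exceed fifteen steps, so the precursor costs more than the key step wins.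

Key step: step 2

Assumption: (S)-(+)-terpinen-4-ol (1) is taken as commercially available in high enantiomeric purity; the C4 centre of 14 (R) corresponds to (S) in 1 only because the CIP priorities change, the spatial arrangement is the same.

## Route

Step 1
Reactants: 1 (S)-(+)-terpinen-4-ol
Product: 2 1-methoxy-4-({[(1S)-4-methyl-1-(propan-2-yl)cyclohex-3-en-1-yl]oxy}methyl)benzene
Conditions: KH, 4-methoxybenzyl chloride, Bu4NI (cat.), THF, 0 °C → reflux
Reagents that add atoms: 4-methoxybenzyl chloride, COc1ccc(CCl)cc1
Why: Williamson etherification of the tertiary potassium alkoxide with a reactive benzylic halide; the stereocentre is not touched. The ether is chosen because it is a poor leaving group, chelates magnesium in step 5, and is removed oxidatively at the end.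

Step 2
Reactants: 2 terpinen-4-yl 4-methoxybenzyl ether
Product: 4 (5R)-5-[(4-methoxybenzyl)oxy]-2-methyl-5-(propan-2-yl)cyclopent-1-ene-1-carbaldehyde, via keto-aldehyde 3 (not isolated)
Conditions: O3, CH2Cl2, −78 °C (Sudan III end point); Me2S, −78 °C → rt; solvent switch; piperidine (0.3 equiv), AcOH (0.3 equiv), toluene, rt → 40 °C
Reagents that add atoms: ozone, [O-][O+]=O
Why: Ozonolysis cleaves the trisubstituted C1=C6 bond of the cyclohexene (terpene C1=C2), which reacts far faster than the anisyl ring, to give the 6-oxoheptanal 3. The secondary amine condenses with the aldehyde in preference to the ketone, and the enamine carbon (C5) adds to the methyl ketone (C1) in a 5-(enolexo)-exo-trig aldol closure; dehydration gives the conjugated tetrasubstituted enal. The closest known reaction is the amine/acid aldol ring contraction of the 6-oxoheptanals obtained from 1-methylcyclohexenes of the p-menthane series, which gives 2-methylcyclopent-1-enecarbaldehydes. The step closes the five-membered ring by forming C1–C5, so the six-membered ring of 1 is contracted and its ring carbon becomes the formyl carbon C6. No new stereocentre is formed; C4 is retained because it is quaternary and cannot enolise. Two selectivities are needed: the aldehyde enamine, not a ketone enolate, must be the nucleophile, which amine/acid conditions in place of hydroxide secure; and ring closure must outrun loss of the β-alkoxy group from the enamine, which the gem-disubstituted C4 (Thorpe–Ingold), the poor leaving group and the low temperature should secure. Once 4 is formed, C5 carries no hydrogen and this elimination is no longer possible.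

Step 3
Reactants: 4 enal
Product: 6 (1S)-1-{(5R)-5-[(4-methoxybenzyl)oxy]-2-methyl-5-(propan-2-yl)cyclopent-1-en-1-yl}but-3-en-1-ol, via diisopinocampheylborinate 5 (not isolated)
Conditions: (−)-Ipc2BOMe, allylMgBr, Et2O, 0 °C → rt; then 4, −78 → −40 °C; NaOH, H2O2, 0 °C → rt
Reagents that add atoms: allylmagnesium bromide, C=CC[Mg]Br
Why: Brown asymmetric allylboration through a chair Zimmerman–Traxler transition state; the reagent from (+)-α-pinene should add to the Si face of the formyl group and give the (S)-carbinol. The C4 centre is remote from the carbonyl and should not override reagent control.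

Step 4
Reactants: 6 homoallylic alcohol
Product: 8 (1R,2R,5R)-5-[(4-methoxybenzyl)oxy]-2-methyl-5-(propan-2-yl)-2-(prop-2-en-1-yl)cyclopentane-1-carbaldehyde, via potassium enolate 7 (not isolated)
Conditions: KH, 18-crown-6, THF, 0 °C → rt; AcOH, −78 °C; then K2CO3 (cat.), MeOH, 0 °C
Reagents that add atoms: none
Why: Anionic oxy-Cope rearrangement, suprafacial across C6–C5=C1. Allylic 1,3-strain with the methyl on C1 keeps H6 eclipsed with the alkene and the oxide on the outside, so the (S)-carbinol delivers the allyl group to the face of C1 that carries the isopropyl group and C1 becomes (R). Protonation and mild base equilibration should place the formyl group trans to the isopropyl group and cis to O4.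

Step 5
Reactants: 8 aldehyde
Product: 9 (1S)-1-[(1S,2R,5R)-5-[(4-methoxybenzyl)oxy]-2-methyl-5-(propan-2-yl)-2-(prop-2-en-1-yl)cyclopentyl]-3-methylbut-3-en-1-ol
Conditions: tributyl(2-methylprop-2-en-1-yl)stannane, MgBr2·OEt2, CH2Cl2, −78 → −20 °C
Reagents that add atoms: tributyl(2-methylprop-2-en-1-yl)stannane, CCCC[Sn](CCCC)(CCCC)CC(C)=C
Why: Chelation-controlled allylstannane addition (Keck conditions, Cram-chelate model). Magnesium bridges the formyl oxygen and the cis β-ether oxygen, and the nucleophile attacks the carbonyl face away from the quaternary C1, which should give the 1,3-anti (6S) alcohol.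

Step 6
Reactants: 9 diene alcohol
Product: 10 (3R,3aS,4S,8aR)-3-[(4-methoxybenzyl)oxy]-6,8a-dimethyl-3-(propan-2-yl)-1,2,3,3a,4,5,8,8a-octahydroazulen-4-ol
Conditions: Grubbs second-generation catalyst (5 mol %), CH2Cl2 (0.005 M), 40 °C
Reagents that add atoms: none
Why: Ring-closing metathesis between a monosubstituted and a 1,1-disubstituted alkene gives the trisubstituted cis-cycloheptene. The two chains are trans on the cyclopentane, which a seven-membered ring accommodates without strain; no stereocentre is affected.

Step 7
Reactants: 10 bicyclic homoallylic alcohol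
Product: 11 (1R,4R,5S,6S,8R,9S)-8,9-epoxy-4-[(4-methoxybenzyl)oxy]daucan-6-ol
Conditions: VO(acac)2 (5 mol %), t-BuOOH (decane), CH2Cl2, 0 °C → rt
Reagents that add atoms: tert-butyl hydroperoxide, CC(C)(C)OO
Why: Vanadium-catalysed hydroxyl-directed epoxidation of a cyclic homoallylic alcohol delivers oxygen syn to the C6 hydroxyl. That face is also the one anti to the angular methyl, so both effects should give the (8R,9S) epoxide; O4 is masked and cannot open it.

Step 8
Reactants: 11 epoxy alcohol; 12 4-methoxybenzoyl chloride
Product: 13 (1R,4R,5S,6S,8R,9S)-8,9-epoxy-4-[(4-methoxybenzyl)oxy]daucan-6-yl 4-methoxybenzoate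
Conditions: Et3N, DMAP (cat.), CH2Cl2, 0 °C → rt
Reagents that add atoms: none
Why: DMAP-catalysed acylation of the only free hydroxyl; the basic medium spares the epoxide and the configuration at C6 is retained.

Step 9
Reactants: 13 protected ester
Product: 14 (1R,4R,5S,6S,8R,9S)-8,9-epoxy-4-hydroxydaucan-6-yl 4-methoxybenzoate
Conditions: DDQ, CH2Cl2/pH 7 phosphate buffer (10:1), 0 °C → rt
Reagents that add atoms: none
Why: Oxidative cleavage of the 4-methoxybenzyl ether (hydride abstraction to the oxocarbenium ion, then hydrolysis). The anisoyl ring is deactivated by its carbonyl group, and the buffered neutral medium should leave epoxide and ester intact.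

## Compound list

1 | (S)-(+)-terpinen-4-ol, (1S)-4-methyl-1-(propan-2-yl)cyclohex-3-en-1-ol | CC1=CC[C@](O)(C(C)C)CC1 | starting material
2 | 1-methoxy-4-({[(1S)-4-methyl-1-(propan-2-yl)cyclohex-3-en-1-yl]oxy}methyl)benzene | CC1=CC[C@](OCc2ccc(OC)cc2)(C(C)C)CC1 | intermediate
3 | (3S)-3-[(4-methoxybenzyl)oxy]-6-oxo-3-(propan-2-yl)heptanal | CC(=O)CC[C@@](OCc1ccc(OC)cc1)(C(C)C)CC=O | intermediate (not isolated)
4 | (5R)-5-[(4-methoxybenzyl)oxy]-2-methyl-5-(propan-2-yl)cyclopent-1-ene-1-carbaldehyde | CC1=C(C=O)[C@](OCc2ccc(OC)cc2)(C(C)C)CC1 | intermediate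
5 | O-[bis(isopinocampheyl)boryl] derivative of 6 (isopinocampheyl groups from (+)-α-pinene) | CC1=C([C@@H](OB([C@@H]2C[C@@H]3C[C@H]([C@H]2C)C3(C)C)[C@@H]2C[C@@H]3C[C@H]([C@H]2C)C3(C)C)CC=C)[C@](OCc2ccc(OC)cc2)(C(C)C)CC1 | intermediate (not isolated)
6 | (1S)-1-{(5R)-5-[(4-methoxybenzyl)oxy]-2-methyl-5-(propan-2-yl)cyclopent-1-en-1-yl}but-3-en-1-ol | CC1=C([C@@H](O)CC=C)[C@](OCc2ccc(OC)cc2)(C(C)C)CC1 | intermediate
7 | potassium (Z)-enolate of 8 | [K+].[O-]/C=C1\[C@](OCc2ccc(OC)cc2)(C(C)C)CC[C@]1(C)CC=C | intermediate (not isolated)
8 | (1R,2R,5R)-5-[(4-methoxybenzyl)oxy]-2-methyl-5-(propan-2-yl)-2-(prop-2-en-1-yl)cyclopentane-1-carbaldehyde | O=C[C@H]1[C@](OCc2ccc(OC)cc2)(C(C)C)CC[C@]1(C)CC=C | intermediate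
9 | (1S)-1-[(1S,2R,5R)-5-[(4-methoxybenzyl)oxy]-2-methyl-5-(propan-2-yl)-2-(prop-2-en-1-yl)cyclopentyl]-3-methylbut-3-en-1-ol | C=C(C)C[C@H](O)[C@H]1[C@](OCc2ccc(OC)cc2)(C(C)C)CC[C@]1(C)CC=C | intermediate
10 | (3R,3aS,4S,8aR)-3-[(4-methoxybenzyl)oxy]-6,8a-dimethyl-3-(propan-2-yl)-1,2,3,3a,4,5,8,8a-octahydroazulen-4-ol | O[C@H]1CC(C)=CC[C@@]2(C)CC[C@@](OCc3ccc(OC)cc3)(C(C)C)[C@H]12 | intermediate
11 | (1R,4R,5S,6S,8R,9S)-8,9-epoxy-4-[(4-methoxybenzyl)oxy]daucan-6-ol (epoxide oxygen cis to O6) | O[C@H]1C[C@@]2(C)O[C@H]2C[C@@]2(C)CC[C@@](OCc3ccc(OC)cc3)(C(C)C)[C@H]12 | intermediate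
12 | 4-methoxybenzoyl chloride | COc1ccc(C(Cl)=O)cc1 | starting material
13 | (1R,4R,5S,6S,8R,9S)-8,9-epoxy-4-[(4-methoxybenzyl)oxy]daucan-6-yl 4-methoxybenzoate | COc1ccc(C(=O)O[C@H]2C[C@@]3(C)O[C@H]3C[C@@]3(C)CC[C@@](OCc4ccc(OC)cc4)(C(C)C)[C@H]23)cc1 | intermediate
14 | (1R,4R,5S,6S,8R,9S)-8,9-epoxy-4-hydroxydaucan-6-yl 4-methoxybenzoate | COc1ccc(C(=O)O[C@H]2C[C@@]3(C)O[C@H]3C[C@@]3(C)CC[C@@](O)(C(C)C)[C@H]23)cc1 | target

## Step count and least certain steps

Total step count: 9. Longest linear sequence: 9 steps (1 → 14).

Step 2 (key step). The most likely failure is loss of the C4 ether oxygen by β-elimination from the aldehyde-derived enamine (a retro-oxa-Michael process) before the ring closes; partial oxidation of the anisyl ring by ozone is a lesser risk. The fallback gives up the terpene for the five-membered ring. It does not set out from a compound of the route: commercial 2-bromo-3-methylcyclopent-2-en-1-one F1 replaces 1, and the sequence comes back to the route at 6. Isopropylmagnesium chloride with CeCl3 should add 1,2 to give racemic 2-bromo-3-methyl-1-(propan-2-yl)cyclopent-2-en-1-ol F2. Etherification as in step 1 gives the racemic bromo ether F3, and bromine–lithium exchange with n-BuLi followed by DMF gives the racemic enal F4. The reagent-controlled allylboration of step 3 then turns the two enantiomers into 6 and its (1S,5S)-diastereomer F5, which should be separable on silica; 6 continues.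

Step 4. Two processes threaten it: leakage through the rotamer with the oxide on the inside, which erodes the transfer of chirality to C1, and β-elimination of the 4-methoxybenzyloxide from the free enolate or during the base equilibration. The fallback sets out from 6 and returns at 8, and keeps the [3,3] shift but removes the enolate. Silylation (TMSCl, imidazole) gives the trimethylsilyl ether F6, thermolysis in a sealed, base-washed tube (about 200 °C, toluene) gives the (Z)-silyl enol ether F7 by the same suprafacial course, and buffered fluoride (TBAF/AcOH) releases 8.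

Step 3. The formyl group sits on a tetrasubstituted alkene next to a quaternary carbon, so addition of the bulky allylborane may be slow, and the higher temperature then needed would lower the facial selectivity. The fallback sets out from 4 and returns at 6. Allylmagnesium bromide adds without control to give 6 and its C6 epimer F8, buffered Dess–Martin oxidation of the mixture gives the allyl ketone F9, and (R)-CBS-catalysed borane reduction sets C6 to give 6.

Step 5. Incomplete chelation would let open-chain addition compete and give the C6 epimer; Lewis-acid-promoted epimerisation at C5 is a second risk. The fallback sets out from 8 and returns at 9 without a new compound: reagent control by asymmetric methallylboration with (−)-Ipc2B(2-methylallyl), which is independent of the chelate.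

Step 7. Hydroxyl delivery in the flexible seven-membered ring may be inefficient and the facial selectivity poor, and the vanadium Lewis acid may open the trisubstituted epoxide. The fallback sets out from 10 and returns at 13 and reverses the order. Acylation of 10 with 12 (Et3N, DMAP) gives the alkene ester F10, and buffered mCPBA then epoxidises the face anti to the angular methyl under steric control to give 13.

## Further compounds

F1 | step 2 | 2-bromo-3-methylcyclopent-2-en-1-one | CC1=C(Br)C(=O)CC1
F2 | step 2 | racemic 2-bromo-3-methyl-1-(propan-2-yl)cyclopent-2-en-1-ol | CC1=C(Br)C(O)(C(C)C)CC1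
F3 | step 2 | racemic 1-({[2-bromo-3-methyl-1-(propan-2-yl)cyclopent-2-en-1-yl]oxy}methyl)-4-methoxybenzene | CC1=C(Br)C(OCc2ccc(OC)cc2)(C(C)C)CC1
F4 | step 2 | racemic 5-[(4-methoxybenzyl)oxy]-2-methyl-5-(propan-2-yl)cyclopent-1-ene-1-carbaldehyde | CC1=C(C=O)C(OCc2ccc(OC)cc2)(C(C)C)CC1
F5 | step 2 | (1S)-1-{(5S)-5-[(4-methoxybenzyl)oxy]-2-methyl-5-(propan-2-yl)cyclopent-1-en-1-yl}but-3-en-1-ol | CC1=C([C@@H](O)CC=C)[C@@](OCc2ccc(OC)cc2)(C(C)C)CC1
F6 | step 4 | trimethylsilyl ether of 6 | CC1=C([C@@H](O[Si](C)(C)C)CC=C)[C@](OCc2ccc(OC)cc2)(C(C)C)CC1
F7 | step 4 | (Z)-trimethylsilyl enol ether of 8 | C[Si](C)(C)O/C=C1\[C@](OCc2ccc(OC)cc2)(C(C)C)CC[C@]1(C)CC=C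
F8 | step 3 | (1R)-1-{(5R)-5-[(4-methoxybenzyl)oxy]-2-methyl-5-(propan-2-yl)cyclopent-1-en-1-yl}but-3-en-1-ol | CC1=C([C@H](O)CC=C)[C@](OCc2ccc(OC)cc2)(C(C)C)CC1
F9 | step 3 | 1-{(5R)-5-[(4-methoxybenzyl)oxy]-2-methyl-5-(propan-2-yl)cyclopent-1-en-1-yl}but-3-en-1-one | CC1=C(C(=O)CC=C)[C@](OCc2ccc(OC)cc2)(C(C)C)CC1
F0 | step 5 | none | none
F10 | step 7 | (3R,3aS,4S,8aR)-3-[(4-methoxybenzyl)oxy]-6,8a-dimethyl-3-(propan-2-yl)-1,2,3,3a,4,5,8,8a-octahydroazulen-4-yl 4-methoxybenzoate | COc1ccc(C(=O)O[C@H]2CC(C)=CC[C@@]3(C)CC[C@@](OCc4ccc(OC)cc4)(C(C)C)[C@H]23)cc1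
A1 | alternative 1 | (R)-(+)-limonene | CC1=CC[C@@H](CC1)C(C)=C
A2 | alternative 1 | (S)-2-methyl-5-(prop-1-en-2-yl)cyclopent-1-ene-1-carbaldehyde | CC1=C(C=O)[C@H](C(C)=C)CC1
A3 | alternative 1 | (3S,3aS,4S,8aR)-6,8a-dimethyl-3-(propan-2-yl)-1,2,3,3a,4,5,8,8a-octahydroazulen-4-ol | O[C@H]1CC(C)=CC[C@@]2(C)CC[C@@H](C(C)C)[C@H]12
A4 | alternative 2 | (R)-3,6-dimethyl-3-(4-methyl-3-oxopentyl)cyclohept-5-en-1-one | CC(C)C(=O)CC[C@]1(C)CC=C(C)CC(=O)C1
A5 | alternative 2 | (3R,3aR,8aR)-3-hydroxy-6,8a-dimethyl-3-(propan-2-yl)-2,3,3a,5,8,8a-hexahydroazulen-4(1H)-one | O=C1CC(C)=CC[C@@]2(C)CC[C@@](O)(C(C)C)[C@H]12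
A6 | alternative 3 | tert-butyl(dimethyl){[1-(2-methylcyclopent-1-en-1-yl)ethenyl]oxy}silane | C=C(O[Si](C)(C)C(C)(C)C)C1=C(C)CCC1
A7 | alternative 3 | methyl 2-diazobut-3-enoate | COC(=O)C(=[N+]=[N-])C=C
A8 | alternative 3 | methyl (8aR)-4-[(tert-butyldimethylsilyl)oxy]-8a-methyl-1,2,3,5,8,8a-hexahydroazulene-6-carboxylate | COC(=O)C1=CC[C@@]2(C)CCCC2=C(O[Si](C)(C)C(C)(C)C)C1
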